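**Retrosynthetic overview**
1. The C40 chain is cut at the two Wittig bonds C11=C12 (formed last) and C11'=C12'. This gives the acetylenic C15 phosphonium salt 20 (ring A), the C10 dialdehyde 21 and the triol dienal 32 (ring B).
2. Both end groups come from one allylic alcohol, 14. Ring A follows by CH2OH → CHO → C≡CH and Sonogashira coupling with the (E)-enol triflate of ethyl acetoacetate. Ring B follows by Sharpless epoxidation anti to O-3, C5 chain extension and trans opening of the oxirane by water at C5.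
3. 14 comes from the cyclic β-keto ester 9 (enol triflate → methyl, ester → CH2OH). 9 is made by closing the C4'–C3' bond of the achiral, acyclic keto aldehyde 7 in a proline-catalysed aldol. 7 is assembled from acetone, ethyl acetoacetate and allyltrimethylsilane.
4. Enabling feature: in the cyclohexene ring of the acetylenic end group the carbinol C3' is 1,3 to C5', the methyl-bearing carbon of the C5'=C6' double bond. With C5' as the ketone of an acetoacetate, C3'(OH)–C4'H2–C5'(=O) is an aldol retron whose donor C4' is the acetyl CH3. The β-keto ester later exchanges the C5' oxygen for CH3 with the double bond fixed at C5'=C6', and its ester carbon becomes alkyne carbon C7'. The triol ring has the same skeleton and the same C3 configuration in space, so one ring closure serves both rings.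
5. Ring order: the carbocycle of both end groups in step 4 (one stereocenter, set by catalysis); the oxirane of ring B in step 18, opened in step 22 (C5 and C6 relayed from C3 through the epoxide).

Key step: step 4

Remark: the target is read as the (3S,5S,6S,3'R) isomer (carotenoid numbering; 3-OH cis to 5-OH, 5-OH trans to 6-OH). The proline enantiomer that gives the (4S)-ketol 9 is chosen by trial.

**Step 1**
Reactants: 1 acetone; 2 ethyl acetoacetate
Product: 3 ethyl 2-acetyl-3-methylbut-2-enoate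
Conditions: TiCl4, pyridine, THF, 0 °C to rt
Reagents that add atoms: none
Why: Knoevenagel condensation of a ketone with a β-keto ester, driven by titanium tetrachloride/pyridine, which binds the water irreversibly; no stereocenter is formed.

**Step 2**
Reactants: 3 ethyl 2-acetyl-3-methylbut-2-enoate; 4 allyltrimethylsilane
Product: 5 ethyl 2-acetyl-3,3-dimethylhex-5-enoate (racemic, labile methine)
Conditions: TiCl4, CH2Cl2, −78 °C; aq. NH4Cl
Reagents that add atoms: none
Why: Hosomi–Sakurai conjugate allylation of the doubly activated alkylidene at its β,β-dimethyl carbon should build the quaternary ring carbon C1 (carotenoid numbering) together with C2 and the masked C3.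

**Step 3**
Reactants: 5 ethyl 2-acetyl-3,3-dimethylhex-5-enoate
Product: 7 ethyl 2-acetyl-3,3-dimethyl-5-oxopentanoate, via ozonide 6 (not isolated)
Conditions: O3, CH2Cl2, −78 °C; Me2S, −78 °C to rt
Reagents that add atoms: ozone, [O-][O+]=O
Why: Ozonolysis with reductive work-up cleaves the only C=C bond to the aldehyde (C3), the α-tert-alkyl β-keto ester being held in its keto form.

**Step 4**
Reactants: 7 ethyl 2-acetyl-3,3-dimethyl-5-oxopentanoate
Product: 9 ethyl (4S)-4-hydroxy-6,6-dimethyl-2-oxocyclohexane-1-carboxylate, via proline enamine 8 (not isolated)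
Conditions: proline (30 mol %) in the antipode that leads to the (4S)-ketol, DMSO, rt
Reagents that add atoms: none
Why: Proline condenses with the acetyl group of 7 to give the terminal enamine 8, whose CH2 carbon (C4') adds to the aldehyde carbon (C3') while the carboxylic acid protonates the aldehyde oxygen, and hydrolysis releases ketol 9 and the catalyst; the closest known reactions are the Hajos–Parrish cyclisation and proline-catalysed ketone–aldehyde aldol additions. The ring closes in the 6-(enolendo)-exo-trig mode and gives the cyclohexanone that becomes the carbocycle of both end groups. The only lasting new stereocenter, the carbinol carbon (C3' of ring A, C3 of ring B), is set by the catalyst, which fixes the aldehyde face in the hydrogen-bonded chair transition state; C1 of 9 is a labile β-keto ester centre that is erased in step 6. The step needs enamine formation toward the methyl group and a ketone donor with an aldehyde acceptor: every other enol or enamine carbon of 7 could only close a four-membered ring, the tert-alkyl group disfavours the conjugated enamino ester, and the gem-dimethyl group favours the folded conformer (Thorpe–Ingold effect). Dehydration of 9 should be held back because its β-keto ester rests largely as the hydrogen-bonded enol.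

**Step 5**
Reactants: 9 ethyl (4S)-4-hydroxy-6,6-dimethyl-2-oxocyclohexane-1-carboxylate
Product: 10 ethyl (4S)-6,6-dimethyl-2-oxo-4-[(triethylsilyl)oxy]cyclohexane-1-carboxylate
Conditions: Et3SiCl, imidazole, DMF, 0 °C
Reagents that add atoms: chlorotriethylsilane, CC[Si](Cl)(CC)CC
Why: Silylation of the secondary alcohol protects O-3 against triflation and oxidation; triethylsilyl is chosen because it is lost in the acidic steps 14 and 22.

**Step 6**
Reactants: 10 ethyl (4S)-6,6-dimethyl-2-oxo-4-[(triethylsilyl)oxy]cyclohexane-1-carboxylate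
Product: 12 ethyl (4S)-6,6-dimethyl-4-[(triethylsilyl)oxy]-2-{[(trifluoromethyl)sulfonyl]oxy}cyclohex-1-ene-1-carboxylate, via sodium enolate 11 (not isolated)
Conditions: NaH, THF, 0 °C; PhNTf2, 0 °C to rt
Reagents that add atoms: N-phenylbis(trifluoromethanesulfonimide), O=S(=O)(N(c1ccccc1)S(=O)(=O)C(F)(F)F)C(F)(F)F
Why: O-Sulfonylation of the stabilised β-keto ester enolate locks the double bond at C5=C6; deprotonation at the doubly activated carbon precludes β-elimination of the silyloxy group.

**Step 7**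
Reactants: 12 ethyl (4S)-6,6-dimethyl-4-[(triethylsilyl)oxy]-2-{[(trifluoromethyl)sulfonyl]oxy}cyclohex-1-ene-1-carboxylate
Product: 13 ethyl (4R)-2,6,6-trimethyl-4-[(triethylsilyl)oxy]cyclohex-1-ene-1-carboxylate
Conditions: MeMgBr, Fe(acac)3 (5 mol %), THF/NMP, −30 °C
Reagents that add atoms: methylmagnesium bromide, C[Mg]Br
Why: Iron-catalysed Kumada-type cross-coupling of a β-keto-ester-derived enol triflate should replace the C5 oxygen by the ring methyl group faster than the hindered ester is attacked (the descriptor changes from S to R only through CIP priorities).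

**Step 8**
Reactants: 13 ethyl (4R)-2,6,6-trimethyl-4-[(triethylsilyl)oxy]cyclohex-1-ene-1-carboxylate
Product: 14 [(4R)-2,6,6-trimethyl-4-[(triethylsilyl)oxy]cyclohex-1-en-1-yl]methanol
Conditions: DIBAL-H, CH2Cl2, −78 °C to rt; Rochelle salt
Reagents that add atoms: none
Why: Hydride reduction of the hindered conjugated ester gives the allylic alcohol, the common precursor of both end groups.

**Step 9**
Reactants: 14 [(4R)-2,6,6-trimethyl-4-[(triethylsilyl)oxy]cyclohex-1-en-1-yl]methanol
Product: 15 (4R)-2,6,6-trimethyl-4-[(triethylsilyl)oxy]cyclohex-1-ene-1-carbaldehyde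
Conditions: Dess–Martin periodinane, NaHCO3, CH2Cl2, 0 °C to rt
Reagents that add atoms: none
Why: Dess–Martin oxidation of the primary allylic alcohol to the enal leaves the silyl ether untouched.

**Step 10**
Reactants: 15 (4R)-2,6,6-trimethyl-4-[(triethylsilyl)oxy]cyclohex-1-ene-1-carbaldehyde
Product: 16 {[(1R)-4-ethynyl-3,5,5-trimethylcyclohex-3-en-1-yl]oxy}triethylsilane
Conditions: Me3SiCHN2, n-BuLi, THF, −78 °C; then 15, −78 °C to rt
Reagents that add atoms: (trimethylsilyl)diazomethane, C[Si](C)(C)C=[N+]=[N-]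
Why: Colvin rearrangement: the lithiated silyldiazomethane adds to the aldehyde, loss of silanolate and N2 gives an alkylidene carbene, and its 1,2-hydrogen shift should deliver the terminal alkyne C7'≡C8'.

**Step 11**
Reactants: 2 ethyl acetoacetate
Product: 17 ethyl (2E)-3-{[(trifluoromethyl)sulfonyl]oxy}but-2-enoate
Conditions: Tf2O, aq. Me4NOH, hexane, 5 °C
Reagents that add atoms: trifluoromethanesulfonic anhydride, O=S(=O)(OS(=O)(=O)C(F)(F)F)C(F)(F)F
Why: O-Triflation of the non-chelated tetramethylammonium enolate should give the (E)-enol triflate, which fixes the later C9'=C10' geometry (a chelating lithium counter-ion would favour the Z isomer).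

**Step 12**
Reactants: 16 {[(1R)-4-ethynyl-3,5,5-trimethylcyclohex-3-en-1-yl]oxy}triethylsilane; 17 ethyl (2E)-3-{[(trifluoromethyl)sulfonyl]oxy}but-2-enoate
Product: 18 ethyl (2E)-3-methyl-5-[(4R)-2,6,6-trimethyl-4-[(triethylsilyl)oxy]cyclohex-1-en-1-yl]pent-2-en-4-ynoate
Conditions: Pd(PPh3)2Cl2 (3 mol %), CuI (6 mol %), Et3N, THF, rt
Reagents that add atoms: none
Why: Sonogashira coupling of the terminal alkyne with the activated vinyl triflate forms C8'–C9' with retention of the (E) geometry; a tertiary amine is used so that no amine adds to the β-triflyloxy enoate.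

**Step 13**
Reactants: 18 ethyl (2E)-3-methyl-5-[(4R)-2,6,6-trimethyl-4-[(triethylsilyl)oxy]cyclohex-1-en-1-yl]pent-2-en-4-ynoate
Product: 19 (2E)-3-methyl-5-[(4R)-2,6,6-trimethyl-4-[(triethylsilyl)oxy]cyclohex-1-en-1-yl]pent-2-en-4-yn-1-ol
Conditions: DIBAL-H, CH2Cl2, −78 °C; Rochelle salt
Reagents that add atoms: none
Why: 1,2-Reduction of the enynoate gives the allylic alcohol without touching the alkyne or the silyl ether.

**Step 14**
Reactants: 19 (2E)-3-methyl-5-[(4R)-2,6,6-trimethyl-4-[(triethylsilyl)oxy]cyclohex-1-en-1-yl]pent-2-en-4-yn-1-ol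
Product: 20 [(2E)-5-[(4R)-4-hydroxy-2,6,6-trimethylcyclohex-1-en-1-yl]-3-methylpent-2-en-4-yn-1-yl]triphenylphosphonium bromide
Conditions: PPh3·HBr, MeOH, 0 °C to rt
Reagents that add atoms: triphenylphosphine hydrobromide, [Br-].c1ccc(cc1)[PH+](c1ccccc1)c1ccccc1
Why: The phosphine hydrobromide ionises the allylic alcohol and the phosphine captures the cation at its primary terminus (classical Wittig-salt formation from allylic alcohols), while the methanolic acid removes the triethylsilyl group.

**Step 15**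
Reactants: 20 [(2E)-5-[(4R)-4-hydroxy-2,6,6-trimethylcyclohex-1-en-1-yl]-3-methylpent-2-en-4-yn-1-yl]triphenylphosphonium bromide; 21 (2E,4E,6E)-2,7-dimethylocta-2,4,6-trienedial
Product: 23 (2E,4E,6E,8E,10E)-13-[(4R)-4-hydroxy-2,6,6-trimethylcyclohex-1-en-1-yl]-2,7,11-trimethyltrideca-2,4,6,8,10-pentaen-12-ynal, via phosphorus ylide 22 (not isolated)
Conditions: NaOMe, MeOH/CH2Cl2, 0 °C to rt, 21 in threefold excess; then heptane, 80 °C
Reagents that add atoms: none
Why: Wittig olefination of the semi-stabilised ylide with an excess of the symmetrical dialdehyde should give the mono-adduct and form C11'=C12'; the hindered (Z) isomer of the new bond is converted to (E) on warming.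

**Step 16**
Reactants: 23 (2E,4E,6E,8E,10E)-13-[(4R)-4-hydroxy-2,6,6-trimethylcyclohex-1-en-1-yl]-2,7,11-trimethyltrideca-2,4,6,8,10-pentaen-12-ynal
Product: 24 (2E,4E,6E,8E,10E)-13-[(4R)-4-hydroxy-2,6,6-trimethylcyclohex-1-en-1-yl]-2,7,11-trimethyltrideca-2,4,6,8,10-pentaen-12-yn-1-ol
Conditions: NaBH4, MeOH/THF, 0 °C
Reagents that add atoms: none
Why: Chemoselective borohydride 1,2-reduction of the polyenal gives the primary allylic alcohol.

**Step 17**
Reactants: 24 (2E,4E,6E,8E,10E)-13-[(4R)-4-hydroxy-2,6,6-trimethylcyclohex-1-en-1-yl]-2,7,11-trimethyltrideca-2,4,6,8,10-pentaen-12-yn-1-ol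
Product: 25 [(2E,4E,6E,8E,10E)-13-[(4R)-4-hydroxy-2,6,6-trimethylcyclohex-1-en-1-yl]-2,7,11-trimethyltrideca-2,4,6,8,10-pentaen-12-yn-1-yl]triphenylphosphonium bromide
Conditions: PPh3·HBr, MeOH/CH2Cl2, 0 °C
Reagents that add atoms: triphenylphosphine hydrobromide, [Br-].c1ccc(cc1)[PH+](c1ccccc1)c1ccccc1
Why: Phosphonium salt formation as in step 14; the polyenyl cation is captured at its unhindered primary end, so the conjugated system is kept.

**Step 18**
Reactants: 14 [(4R)-2,6,6-trimethyl-4-[(triethylsilyl)oxy]cyclohex-1-en-1-yl]methanol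
Product: 26 [(1R,4S,6R)-2,2,6-trimethyl-4-[(triethylsilyl)oxy]-7-oxabicyclo[4.1.0]heptan-1-yl]methanol (oxirane anti to the silyloxy group)
Conditions: Ti(OiPr)4 (20 mol %), D-(−)-diethyl tartrate (25 mol %), t-BuOOH, 4 Å molecular sieves, CH2Cl2, −20 °C
Reagents that add atoms: tert-butyl hydroperoxide, CC(C)(C)OO
Why: Sharpless asymmetric epoxidation: the titanium tartrate complex binds the allylic hydroxyl and, with D-(−)-diethyl tartrate, should deliver oxygen to the ring face opposite the C4 silyloxy group (reagent control reinforced by the substrate), setting both oxirane carbons (C5 and C6 of the carotenoid).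

**Step 19**
Reactants: 26 [(1R,4S,6R)-2,2,6-trimethyl-4-[(triethylsilyl)oxy]-7-oxabicyclo[4.1.0]heptan-1-yl]methanol
Product: 27 (1S,4S,6R)-2,2,6-trimethyl-4-[(triethylsilyl)oxy]-7-oxabicyclo[4.1.0]heptane-1-carbaldehyde
Conditions: Dess–Martin periodinane, NaHCO3, CH2Cl2, 0 °C to rt
Reagents that add atoms: none
Why: Buffered Dess–Martin oxidation gives the epoxy aldehyde without opening the oxirane or cleaving the silyl ether.

**Step 20**
Reactants: 27 (1S,4S,6R)-2,2,6-trimethyl-4-[(triethylsilyl)oxy]-7-oxabicyclo[4.1.0]heptane-1-carbaldehyde; 28 diethyl [(2E)-3-cyano-2-methylprop-2-en-1-yl]phosphonate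
Product: 29 (2E,4E)-3-methyl-5-[(1S,4S,6R)-2,2,6-trimethyl-4-[(triethylsilyl)oxy]-7-oxabicyclo[4.1.0]heptan-1-yl]penta-2,4-dienenitrile
Conditions: NaH, THF, 0 °C to rt; chromatographic removal of the (2Z) isomer
Reagents that add atoms: none
Why: Horner–Wadsworth–Emmons olefination with the C5 nitrile phosphonate should form the (E) C7=C8 bond and bring in C8–C11.

**Step 21**
Reactants: 29 (2E,4E)-3-methyl-5-[(1S,4S,6R)-2,2,6-trimethyl-4-[(triethylsilyl)oxy]-7-oxabicyclo[4.1.0]heptan-1-yl]penta-2,4-dienenitrile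
Product: 31 (2E,4E)-3-methyl-5-[(1S,4S,6R)-2,2,6-trimethyl-4-[(triethylsilyl)oxy]-7-oxabicyclo[4.1.0]heptan-1-yl]penta-2,4-dienal, via aluminium aldimine 30 (not isolated)
Conditions: DIBAL-H, toluene, −78 °C; then wet silica gel
Reagents that add atoms: water, O
Why: DIBAL-H adds once to the nitrile at −78 °C and the N-aluminio aldimine is hydrolysed on work-up to the dienal; the tetrasubstituted oxirane should be inert at this temperature.

**Step 22**
Reactants: 31 (2E,4E)-3-methyl-5-[(1S,4S,6R)-2,2,6-trimethyl-4-[(triethylsilyl)oxy]-7-oxabicyclo[4.1.0]heptan-1-yl]penta-2,4-dienal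
Product: 32 (2E,4E)-3-methyl-5-[(1S,2S,4S)-1,2,4-trihydroxy-2,6,6-trimethylcyclohexyl]penta-2,4-dienal
Conditions: HClO4 (3 % aq.), THF, 0 °C
Reagents that add atoms: water, O
Why: Acid-catalysed epoxide hydrolysis: the dienal deactivates C6, so the protonated oxirane should open at the tertiary C5 with water entering anti to the oxirane oxygen (trans-diaxial opening; inversion at C5, retention at C6) on the face of O-3, giving the (5S,6S) trans-diol, while the triethylsilyl ether is hydrolysed in the same operation.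

**Step 23**
Reactants: 25 [(2E,4E,6E,8E,10E)-13-[(4R)-4-hydroxy-2,6,6-trimethylcyclohex-1-en-1-yl]-2,7,11-trimethyltrideca-2,4,6,8,10-pentaen-12-yn-1-yl]triphenylphosphonium bromide; 32 (2E,4E)-3-methyl-5-[(1S,2S,4S)-1,2,4-trihydroxy-2,6,6-trimethylcyclohexyl]penta-2,4-dienal
Product: 34 (3S,5S,6S,3'R)-7',8'-didehydro-5,6-dihydro-β,β-carotene-3,5,6,3'-tetrol (all-E), via phosphorus ylide 33 (not isolated)
Conditions: NaOMe, MeOH/CH2Cl2, 0 °C to rt; then EtOH, 60 °C, dark, argon
Reagents that add atoms: none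
Why: Wittig olefination under basic conditions, which the free hydroxyls and the acid-sensitive allylic tertiary alcohol should tolerate, forms C11=C12; the hindered (11Z) isomer is equilibrated to the all-(E) target by gentle warming.

**Compound list**
1 | acetone | CC(C)=O | starting material
2 | ethyl acetoacetate | CCOC(=O)CC(C)=O | starting material
3 | ethyl 2-acetyl-3-methylbut-2-enoate | CCOC(=O)C(C(C)=O)=C(C)C | intermediate
4 | allyltrimethylsilane | C=CC[Si](C)(C)C | starting material
5 | ethyl 2-acetyl-3,3-dimethylhex-5-enoate (racemic) | CCOC(=O)C(C(C)=O)C(C)(C)CC=C | intermediate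
6 | ozonide of 5, ethyl 2-acetyl-3,3-dimethyl-4-(1,2,4-trioxolan-3-yl)butanoate | CCOC(=O)C(C(C)=O)C(C)(C)CC1OCOO1 | intermediate (not isolated)
7 | ethyl 2-acetyl-3,3-dimethyl-5-oxopentanoate | CCOC(=O)C(C(C)=O)C(C)(C)CC=O | intermediate
8 | 1-[3-(ethoxycarbonyl)-4,4-dimethyl-6-oxohex-1-en-2-yl]pyrrolidine-2-carboxylic acid (proline enamine of 7; the structure does not show the hand of the proline) | C=C(N1CCCC1C(=O)O)C(C(=O)OCC)C(C)(C)CC=O | intermediate (not isolated)
9 | ethyl (4S)-4-hydroxy-6,6-dimethyl-2-oxocyclohexane-1-carboxylate (C1 epimers and enol) | O=C1C(C(=O)OCC)C(C)(C)C[C@H](O)C1 | intermediate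
10 | ethyl (4S)-6,6-dimethyl-2-oxo-4-[(triethylsilyl)oxy]cyclohexane-1-carboxylate | O=C1C(C(=O)OCC)C(C)(C)C[C@H](O[Si](CC)(CC)CC)C1 | intermediate
11 | sodium enolate of 10 | [Na+].[O-]C1=C(C(=O)OCC)C(C)(C)C[C@H](O[Si](CC)(CC)CC)C1 | intermediate (not isolated)
12 | ethyl (4S)-6,6-dimethyl-4-[(triethylsilyl)oxy]-2-{[(trifluoromethyl)sulfonyl]oxy}cyclohex-1-ene-1-carboxylate | O=S(=O)(OC1=C(C(=O)OCC)C(C)(C)C[C@H](O[Si](CC)(CC)CC)C1)C(F)(F)F | intermediate
13 | ethyl (4R)-2,6,6-trimethyl-4-[(triethylsilyl)oxy]cyclohex-1-ene-1-carboxylate | CC1=C(C(=O)OCC)C(C)(C)C[C@H](O[Si](CC)(CC)CC)C1 | intermediate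
14 | [(4R)-2,6,6-trimethyl-4-[(triethylsilyl)oxy]cyclohex-1-en-1-yl]methanol | CC1=C(CO)C(C)(C)C[C@H](O[Si](CC)(CC)CC)C1 | intermediate
15 | (4R)-2,6,6-trimethyl-4-[(triethylsilyl)oxy]cyclohex-1-ene-1-carbaldehyde | CC1=C(C=O)C(C)(C)C[C@H](O[Si](CC)(CC)CC)C1 | intermediate
16 | {[(1R)-4-ethynyl-3,5,5-trimethylcyclohex-3-en-1-yl]oxy}triethylsilane | CC1=C(C#C)C(C)(C)C[C@H](O[Si](CC)(CC)CC)C1 | intermediate
17 | ethyl (2E)-3-{[(trifluoromethyl)sulfonyl]oxy}but-2-enoate | CCOC(=O)/C=C(C)/OS(=O)(=O)C(F)(F)F | intermediate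
18 | ethyl (2E)-3-methyl-5-[(4R)-2,6,6-trimethyl-4-[(triethylsilyl)oxy]cyclohex-1-en-1-yl]pent-2-en-4-ynoate | CC1=C(C#C/C(C)=C/C(=O)OCC)C(C)(C)C[C@H](O[Si](CC)(CC)CC)C1 | intermediate
19 | (2E)-3-methyl-5-[(4R)-2,6,6-trimethyl-4-[(triethylsilyl)oxy]cyclohex-1-en-1-yl]pent-2-en-4-yn-1-ol | CC1=C(C#C/C(C)=C/CO)C(C)(C)C[C@H](O[Si](CC)(CC)CC)C1 | intermediate
20 | [(2E)-5-[(4R)-4-hydroxy-2,6,6-trimethylcyclohex-1-en-1-yl]-3-methylpent-2-en-4-yn-1-yl]triphenylphosphonium bromide | CC1=C(C#C/C(C)=C/C[P+](c2ccccc2)(c2ccccc2)c2ccccc2)C(C)(C)C[C@H](O)C1.[Br-] | intermediate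
21 | (2E,4E,6E)-2,7-dimethylocta-2,4,6-trienedial | O=C/C(C)=C/C=C/C=C(C)/C=O | starting material
22 | phosphorus ylide of 20 | CC1=C(C#C/C(C)=C/C=P(c2ccccc2)(c2ccccc2)c2ccccc2)C(C)(C)C[C@H](O)C1 | intermediate (not isolated)
23 | (2E,4E,6E,8E,10E)-13-[(4R)-4-hydroxy-2,6,6-trimethylcyclohex-1-en-1-yl]-2,7,11-trimethyltrideca-2,4,6,8,10-pentaen-12-ynal | CC1=C(C#C/C(C)=C/C=C/C(C)=C/C=C/C=C(C)/C=O)C(C)(C)C[C@H](O)C1 | intermediate
24 | (2E,4E,6E,8E,10E)-13-[(4R)-4-hydroxy-2,6,6-trimethylcyclohex-1-en-1-yl]-2,7,11-trimethyltrideca-2,4,6,8,10-pentaen-12-yn-1-ol | CC1=C(C#C/C(C)=C/C=C/C(C)=C/C=C/C=C(C)/CO)C(C)(C)C[C@H](O)C1 | intermediate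
25 | [(2E,4E,6E,8E,10E)-13-[(4R)-4-hydroxy-2,6,6-trimethylcyclohex-1-en-1-yl]-2,7,11-trimethyltrideca-2,4,6,8,10-pentaen-12-yn-1-yl]triphenylphosphonium bromide | CC1=C(C#C/C(C)=C/C=C/C(C)=C/C=C/C=C(C)/C[P+](c2ccccc2)(c2ccccc2)c2ccccc2)C(C)(C)C[C@H](O)C1.[Br-] | intermediate
26 | [(1R,4S,6R)-2,2,6-trimethyl-4-[(triethylsilyl)oxy]-7-oxabicyclo[4.1.0]heptan-1-yl]methanol | OC[C@@]12O[C@]1(C)C[C@@H](O[Si](CC)(CC)CC)CC2(C)C | intermediate
27 | (1S,4S,6R)-2,2,6-trimethyl-4-[(triethylsilyl)oxy]-7-oxabicyclo[4.1.0]heptane-1-carbaldehyde | O=C[C@@]12O[C@]1(C)C[C@@H](O[Si](CC)(CC)CC)CC2(C)C | intermediate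
28 | diethyl [(2E)-3-cyano-2-methylprop-2-en-1-yl]phosphonate | CCOP(=O)(C/C(C)=C/C#N)OCC | starting material
29 | (2E,4E)-3-methyl-5-[(1S,4S,6R)-2,2,6-trimethyl-4-[(triethylsilyl)oxy]-7-oxabicyclo[4.1.0]heptan-1-yl]penta-2,4-dienenitrile | N#C/C=C(C)/C=C/[C@@]12O[C@]1(C)C[C@@H](O[Si](CC)(CC)CC)CC2(C)C | intermediate
30 | N-(diisobutylalumanyl) aldimine derived from 29 | CC(C)C[Al](CC(C)C)N=C/C=C(C)/C=C/[C@@]12O[C@]1(C)C[C@@H](O[Si](CC)(CC)CC)CC2(C)C | intermediate (not isolated)
31 | (2E,4E)-3-methyl-5-[(1S,4S,6R)-2,2,6-trimethyl-4-[(triethylsilyl)oxy]-7-oxabicyclo[4.1.0]heptan-1-yl]penta-2,4-dienal | O=C/C=C(C)/C=C/[C@@]12O[C@]1(C)C[C@@H](O[Si](CC)(CC)CC)CC2(C)C | intermediate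
32 | (2E,4E)-3-methyl-5-[(1S,2S,4S)-1,2,4-trihydroxy-2,6,6-trimethylcyclohexyl]penta-2,4-dienal | O=C/C=C(C)/C=C/[C@]1(O)C(C)(C)C[C@H](O)C[C@]1(C)O | intermediate
33 | phosphorus ylide of 25 | CC1=C(C#C/C(C)=C/C=C/C(C)=C/C=C/C=C(C)/C=P(c2ccccc2)(c2ccccc2)c2ccccc2)C(C)(C)C[C@H](O)C1 | intermediate (not isolated)
34 | (3S,5S,6S,3'R)-7',8'-didehydro-5,6-dihydro-β,β-carotene-3,5,6,3'-tetrol | CC1=C(C#C/C(C)=C/C=C/C(C)=C/C=C/C=C(C)/C=C/C=C(C)/C=C/[C@]2(O)C(C)(C)C[C@H](O)C[C@]2(C)O)C(C)(C)C[C@H](O)C1 | target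

**Step count**
Total: 23 steps. Longest linear sequence: 17 steps (steps 1–10, 12–17 and 23).

**Steps most likely to fail**

1. Step 4 (key aldol). Enamine formation at the hindered acetyl group may be slow, the two aldehyde faces may be poorly discriminated, and the ketol may lose water, so the ring closure could proceed without useful enantiocontrol. Fallback (resolution in place of asymmetric catalysis): from 7, pyrrolidinium acetate (10 mol %, CH2Cl2, rt) closes the same bond to the racemic ketol F1. Candida antarctica lipase B and vinyl acetate (tert-butyl methyl ether, rt) then acylate one enantiomer; by the Kazlauskas rule the (4S)-alcohol is expected to react faster. The (4S)-acetate F2 is separated and methanolysed (K2CO3, MeOH, 0 °C), rejoining the route at 9. Should the enzyme prefer the other enantiomer, the unreacted alcohol is 9 itself.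

2. Step 22 (epoxide hydrolysis). The C5 cation may lose a proton to give allylic alcohols or undergo ring contraction, water may attack with poor facial or positional control, and the dienal may isomerise under acid. Fallback (tethered oxygen delivery in place of intermolecular hydrolysis): from 31, Bu4NF (THF, 0 °C) gives the hydroxy epoxide F3, and Boc2O/DMAP (MeCN) gives its tert-butyl carbonate F4. BF3·OEt2 (CH2Cl2, −40 °C) then makes the carbonate carbonyl oxygen open the oxirane at C5 from the face of O-3, with loss of isobutene, to give the bridged cyclic carbonate F5. K2CO3 in MeOH cleaves the carbonate and rejoins the route at 32.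

3. Step 20 (C5 olefination). The trisubstituted C9=C10 bond may scramble through the delocalised phosphonate carbanion, and addition to the neopentyl-type epoxy aldehyde may be sluggish. Fallback (cross-coupling with a geometry-defined C4 unit in place of olefination with a C5 unit): from 27, Takai iodo-olefination (CrCl2, CHI3, THF, 0 °C) gives the (E)-vinyl iodide F6. Stille coupling with the known (E)-3-(tributylstannyl)but-2-en-1-ol (Pd(MeCN)2Cl2, DMF, rt) gives the dienol F7 with both double bonds defined. MnO2 (CH2Cl2, rt) oxidises it to the dienal, rejoining the route at 31 (29 and 30 are bypassed).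

**Further compounds**
F1 | step 4 | racemic ethyl 4-hydroxy-6,6-dimethyl-2-oxocyclohexane-1-carboxylate | O=C1C(C(=O)OCC)C(C)(C)CC(O)C1
F2 | step 4 | ethyl (4S)-4-acetoxy-6,6-dimethyl-2-oxocyclohexane-1-carboxylate | O=C1C(C(=O)OCC)C(C)(C)C[C@H](OC(C)=O)C1
F3 | step 22 | (2E,4E)-5-[(1S,4S,6R)-4-hydroxy-2,2,6-trimethyl-7-oxabicyclo[4.1.0]heptan-1-yl]-3-methylpenta-2,4-dienal | O=C/C=C(C)/C=C/[C@@]12O[C@]1(C)C[C@@H](O)CC2(C)C
F4 | step 22 | tert-butyl carbonate of F3 (carbonate on the ring secondary oxygen) | O=C/C=C(C)/C=C/[C@@]12O[C@]1(C)C[C@@H](OC(=O)OC(C)(C)C)CC2(C)C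
F5 | step 22 | cyclic carbonate of 32 bridging O-3 and O-5 (carotenoid numbering), 6-OH free | O=C/C=C(C)/C=C/[C@]1(O)C(C)(C)C[C@@H]2OC(=O)O[C@@]1(C)C2
F6 | step 20 | triethyl{[(1S,4S,6R)-1-[(E)-2-iodoethenyl]-2,2,6-trimethyl-7-oxabicyclo[4.1.0]heptan-4-yl]oxy}silane | I/C=C/[C@@]12O[C@]1(C)C[C@@H](O[Si](CC)(CC)CC)CC2(C)C
F7 | step 20 | (2E,4E)-3-methyl-5-[(1S,4S,6R)-2,2,6-trimethyl-4-[(triethylsilyl)oxy]-7-oxabicyclo[4.1.0]heptan-1-yl]penta-2,4-dien-1-ol | OC/C=C(C)/C=C/[C@@]12O[C@]1(C)C[C@@H](O[Si](CC)(CC)CC)CC2(C)C
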